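## Structural features

Clerodane numbering is used throughout: ring A = C1–C5, C10; ring B = C5–C10; C18 on C4; C19 on C5; C17 on C8; C20 on C9; furan C13–C16 with C16 on C1; C12 and C11 on C13.

The target has five rings: a cis-fused decalin (rings A and B), an α-alkylidene γ-lactone spanning C4 and C5 (C18 carbonyl, C19 methylene, C3=C4 endocyclic to ring A), a seven-membered ketone ring C (C1, C10, C9, C11, C12, C13, C16), and a furan bonded to C1 through C16 and carrying the C12 ketone on C13. Rings A, B and C all meet at C10, so the decalin is peri-annulated by the furan-fused cycloheptanone. There are five stereocentres: the contiguous C1 (R), C10 (S), quaternary C9 (R, C20 methyl) and quaternary C5 (S, C19), with H1, H10, C19 and C20 on one face, and the separate C7 (S), whose acetoxy group is trans to C19. Fragile parts are the furan (acid, electrophilic oxidants), the allylic acetate beside the C8=C17 methylene (ionisation, zerovalent palladium), the conjugated lactone (bases, hard nucleophiles) and the acidic C11 methylene. The main difficulty is quaternary C9, flanked by the C8 methylene, ring-fusion C10 and ring C; the second is the furan at C1, which sits on the concave face of the cis-decalin. The key step uses the fact that C9 lies between an exocyclic alkene (C8=C17) and a carbon α to a ketone (C11–C12=O). The first is what an allylsilane leaves after reacting at its γ-carbon, the second what an oxidised enol ether leaves, and both π-systems hang from the neighbouring atoms C9 and C10 through C1 and the planar furan.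

## Logic of the disconnections

29 ⇒ 28. The C9–C11 bond is cut. This removes ring C and the quaternary C9 in one stroke and leaves a decalin with a C9=C8 allylsilane and a C12 silyl enol ether. The forward step must oxidise this pair selectively, close a seven-membered ring, and form the bond on the C9 face syn to C1.

28 ⇒ 27 ⇒ 26. The O–Si bond at C12 and the O–acyl bond at C7 are cut. The enol ether is the most labile group and is made last. The acetate is added only after the palladium step, because a 2-(silylmethyl)allyl acetate would ionise with zerovalent palladium to a trimethylenemethane complex. The forward steps need soft enolisation of the methyl ketone only, and acylation that spares the allylsilane.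

26 ⇒ 22 + 23. The C8–C17 bond is cut to an enol triflate and a silylmethyl metal. This keeps the acid-labile allylsilane out of the route until three steps from the end. The coupling must work at a tetrasubstituted triflate beside a free hydroxyl and a ketone, so zinc is used in place of magnesium.

22 ⇒ 20 ⇒ 19 ⇒ 18 ⇒ 17. The C7–H bond, the O–S bond and the C7 oxidation level are taken back to the C7=C8 silyl enol ether. Setting C7 by hydride delivery to a C7 ketone makes it independent of the face of the earlier oxidation. The diosphenol places the triflate on C8 with the double bond at C8=C9 without enolising a ketone that has an oxygenated α-carbon. The forward steps need an oxidation that spares the furan, reagent-controlled reduction, and a C12 mask that lasts until after the hydride steps.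

17 ⇒ 16 ⇒ 15 ⇒ 14. The C4–C18 and C18–O bonds are cut (carbon monoxide supplies C18), and C19 goes back to an ester. A C4 ketone beside quaternary C5 can enolise only towards C3, so the C3=C4 position is fixed. The lactone is reduced to a β-keto ester. The forward steps need ester reduction beside an enol triflate and a carbonylative ring closure.

14 ⇒ 13 ⇒ 12 ⇒ 5 + 8. The C1–H bond, then the C1–O bond, then the C1–C16 bond are cut. A nucleophile would approach C1 from the convex face and put the furan on the wrong side. So the furan is added to a C1 carbonyl, the oxygen is removed reductively, and hydrogen is delivered from the convex face. This splits off the whole furan fragment. The forward steps need site selectivity between the C1 and C4 carbonyls and facial selectivity in the hydrogenation.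

8 ⇒ 7 ⇒ 6. The ketal C–O bonds and the C12–C11 bond are cut. The furan reaches a one-step-from-commercial acid. The ketal must survive base and hydride and direct metalation to C2.

5 ⇒ 4 + 2, then 4 ⇒ 3 and 2 ⇒ 1. The C5–C6 and C9–C10 bonds are cut (Diels–Alder retron: cyclohexene with oxygen on C8, cis fusion, angular ester). One step then assembles all carbons of rings A and B with C19 and C20, oxygen at C1, C4 and C8, and the C5/C10 configuration. The forward step must join C9 to C10 (not C6 to C10) and needs enantiofacial control by a chiral Lewis acid; 4 and 2 come from a hydroquinone ester and an ethyl vinyl ketone by oxidation and silylation.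

## Other disconnections considered

Alternative 1: The cut is C5–C6, with C3–O made in exchange. The bridged eight-membered enol ether A1 (oxygen between C3 and C7, C7=C6 exocyclic, C4=C5 in the lactone) is heated, and a Claisen rearrangement gives the 7-oxo compound A2.
- In favour: it needs no reagent, transfers the C3 configuration to quaternary C5 stereospecifically, and places a carbonyl exactly at C7.
- Against: A1 must already hold quaternary C9, ring C and the furan, so the hardest centre is not addressed. A1 also contains an acid-labile 2-alkoxy-1,3-diene in a bridged medium ring that is itself hard to close, and the allyl partner is a tetrasubstituted electron-poor alkene held in a boat-like array. A2 still needs a face-selective 1,2-reduction at C7 and acetylation.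
- Comparison: structurally it builds C5, which the chosen plan sets in step 3, but not C9. Mechanistically it is the better of the two, since the rearrangement is established and stereospecific whereas the anodic closure is untested on this ring size. In step economy it is worse: the substrate is at least as complex as 28 and two steps follow the key step instead of none.

Alternative 2: The cut runs through the furan. The 2-ethynyl cycloheptenone A3 is treated with AuCl3 in wet acetonitrile; the C16 carbonyl oxygen closes onto C15, water adds at C12, and the 12-hydroxy furan A4 results, to be oxidised to 29.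
- In favour: this type of gold catalysis is known and mild. The sensitive furan appears only at the end, whereas in the chosen route it must survive osmylation, periodinane oxidation and palladium; on functional-group safety the alternative is the better plan.
- Against: only C–O bonds and no stereocentre are formed. Ring C, quaternary C9 and a C16 ketone next to a now epimerisable C1 must all be present in A3. Terminal alkynes are the weaker substrates for this cyclisation, the gold salt meets an allylic acetate, and one oxidation step follows.
- Comparison: A3 is harder to reach than 28; the mechanism is better precedented; step economy is worse by one step after the key step and a longer approach.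

Alternative 3: The cut is C1–C16. In A5 the furan is tethered through C11–C12 to an already quaternary C9; Me2AlCl activates the 1,3-dien-18,19-olide, C16 adds to C1, and the ring C-closed silyl ether A6 results.
- In favour: it follows the likely biogenesis, and the tether delivers the furan to the concave face at C1 with no further control. Here the alternative is better than the chosen plan, which spends steps 6–8 and an uncertain hydrogenation on C1. A 3-alkylfuran also reacts at C16, the correct carbon.
- Against: A5 must carry quaternary C9 with its side chain next to the C8 methylene and C7 acetate, which is the classical clerodane problem left unsolved. A lactone dienoate is a weak acceptor for 1,6-addition, and the Lewis acid meets an allylic acetate and a furan. Protonation may occur at C4 instead of C2. Desilylation and oxidation at C12 follow (two steps).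
- Comparison: both key steps close ring C and set one stereocentre, so they are equal in bonds and rings formed. The chosen plan creates the quaternary centre, the alternative the tertiary one. The alternative's polar mechanism is closer to known reactions; its step economy is worse by two steps after the key step.

Key step: step 19

**Remarks on the chemistry**
- Checked centre by centre, 28 and 29 have the same configuration at C1, C5, C7 and C10 (1R,5S,7S,10S), and 29 adds 9R (C20 cis to H10); no structural correction was needed. The lactone is an α-alkylidene γ-lactone (C3=C4 exocyclic to the lactone ring), not a butenolide in the strict sense.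
- The skeleton of 28 is kept. What is changed on the way to it: acetylation comes after the palladium coupling; a zinc reagent replaces the Grignard reagent; the C8 triflate is made from a diosphenol; C1 is set by hydrogenation.
- Assumption: the sense of induction of the Sm(OTf)3–pybox complex follows the ligand; the antipode that gives the (5S,10S) adduct is used.
- Assumption: auxiliary centres that are destroyed later (C9 in 5–18, C1 in 11 and 12, C7 in 18) are drawn as expected, but either epimer serves.

## Steps

Step 1
Reactants: 1 pent-1-en-3-one
Product: 2 (Z)-triisopropyl(penta-1,3-dien-3-yloxy)silane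
Conditions: i-Pr3SiOTf, Et3N, Et2O, 0 °C
Reagents that add atoms: triisopropylsilyl trifluoromethanesulfonate, CC(C)[Si](OS(=O)(=O)C(F)(F)F)(C(C)C)C(C)C
Why: Soft enolisation and O-silylation give the (Z)-enol ether, in which the terminal methyl is in the reactive outside position of the diene; the bulky silyl group lets the enol ether last until step 12.

Step 2
Reactants: 3 methyl 2,5-dihydroxybenzoate
Product: 4 methyl 3,6-dioxocyclohexa-1,4-diene-1-carboxylate
Conditions: Ag2O, MgSO4, CH2Cl2, rt; used at once
Reagents that add atoms: none
Why: Two-electron oxidation of the hydroquinone to the quinone; the ester-bearing double bond becomes the most electron-poor alkene.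

Step 3
Reactants: 4 methyl 3,6-dioxocyclohexa-1,4-diene-1-carboxylate; 2 (Z)-triisopropyl(penta-1,3-dien-3-yloxy)silane
Product: 5 cis-fused Diels–Alder adduct (C1=O, C2=C3, C4=O, CO2Me on C5, C7=C8 with OSi(i-Pr)3 on C8, CH3 on C9)
Conditions: Sm(OTf)3 (10 mol%), (S,S)-Ph-pybox (12 mol%), 4 Å molecular sieves, THF, −78 °C
Reagents that add atoms: none
Why: Enantioselective Diels–Alder reaction of a quinone ester: two-point binding of the C4 carbonyl and the ester to the samarium–pybox complex activates C5=C10 and shields one face; the enol-ether β-carbon C9 bonds to the doubly activated C10 and C6 to C5. Suprafacial addition to the ring alkene makes the fusion cis (H10 syn to the ester), which sets C5 and C10.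

Step 4
Reactants: 6 3-furoic acid
Product: 7 1-(furan-3-yl)ethan-1-one
Conditions: MeLi (2.2 equiv), Et2O, 0 °C to rt; aq. NH4Cl
Reagents that add atoms: methyllithium, [Li]C
Why: Methyllithium adds to the lithium carboxylate and stops at the gem-dialkoxide, which gives the methyl ketone on hydrolysis; this methyl becomes C11.

Step 5
Reactants: 7 1-(furan-3-yl)ethan-1-one
Product: 8 2-(furan-3-yl)-2-methyl-1,3-dioxolane
Conditions: HOCH2CH2OH, TsOH (cat.), benzene, reflux, Dean–Stark
Reagents that add atoms: ethylene glycol, OCCO
Why: Acid-catalysed ketalisation masks the C12 ketone against the organometallic, enolate and hydride chemistry of steps 6–15 and supplies an oxygen that directs lithiation to C2.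

Step 6
Reactants: 8 2-(furan-3-yl)-2-methyl-1,3-dioxolane; 5 cis-fused Diels–Alder adduct
Product: 12 C1 tertiary acetate of the furyl adduct (C2=C3 and C4=O retained), via 2-lithiofuran ketal 9 (not isolated), via furylcerium dichloride 10 (not isolated), via C1 cerium alkoxide 11 (not isolated)
Conditions: 8, n-BuLi, THF, −78 to 0 °C; CeCl3, −78 °C; 5, −78 °C; Ac2O, −78 to 0 °C
Reagents that add atoms: acetic anhydride, CC(=O)OC(C)=O
Why: Directed lithiation at furan C2 (α to the ring oxygen, next to the coordinating dioxolane), transmetalation to the weakly basic organocerium, and 1,2-addition to the C1 carbonyl, which is flanked by a CH whereas C4 is shielded by quaternary C5. In situ acetylation makes the tertiary alkoxide a leaving group; its configuration is irrelevant because C1 becomes trigonal in step 7.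

Step 7
Reactants: 12 C1 tertiary acetate of the furyl adduct
Product: 13 β,γ-unsaturated ketone (C1=C2 bearing the furyl group, C3H2, C4=O)
Conditions: SmI2 (2.2 equiv), THF–MeOH, −78 °C
Reagents that add atoms: none
Why: Samarium diiodide reduction of a γ-acyloxy enone: electron transfer expels the γ-acetate and gives a samarium dienolate, whose kinetic protonation at the α-carbon C3 leaves C1=C2 conjugated with the furan.

Step 8
Reactants: 13 β,γ-unsaturated ketone
Product: 14 (1R)-1-furyl C4 ketone (H1 cis to H10 and to the C5 ester)
Conditions: H2 (1 atm), 5% Pd/C, EtOAc, Et3N (trace), rt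
Reagents that add atoms: none
Why: Heterogeneous syn-hydrogenation of the furan-conjugated trisubstituted alkene. To avoid allylic strain with the furan, the C10–C9 bond stands pseudoaxial and blocks the lower face, so hydrogen reaches C1 from the face of H10 and the furan ends up cis to C9; the hindered silyl enol ether and the furan ring react much more slowly.

Step 9
Reactants: 14 (1R)-1-furyl C4 ketone
Product: 15 C4 enol triflate (C3=C4)
Conditions: KN(SiMe3)2, THF, −78 °C; PhNTf2, −78 to 0 °C
Reagents that add atoms: N-phenylbis(trifluoromethanesulfonimide), O=S(=O)(N(c1ccccc1)S(=O)(=O)C(F)(F)F)C(F)(F)F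
Why: Only C3 carries α-hydrogens (C5 is quaternary), so enolate formation and O-sulfonylation give the C3=C4 enol triflate regiospecifically.

Step 10
Reactants: 15 C4 enol triflate
Product: 16 C19 primary alcohol
Conditions: i-Bu2AlH (3 equiv), CH2Cl2, −78 to −20 °C; aq. potassium sodium tartrate
Reagents that add atoms: none
Why: Hydride reduction of the neopentyl ester to the alcohol; enol triflate, silyl enol ether and ketal are inert to i-Bu2AlH at low temperature.

Step 11
Reactants: 16 C19 primary alcohol
Product: 17 18,19-lactone (α-alkylidene γ-lactone, C3=C4) with the C8 silyl enol ether intact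
Conditions: Pd(PPh3)4 (10 mol%), CO (1 atm), Et3N, LiCl, DMF, 60 °C
Reagents that add atoms: carbon monoxide, [C-]#[O+]
Why: Carbonylative lactonisation: oxidative addition of zerovalent palladium to the enol triflate, CO insertion, and 5-exo capture of the acylpalladium by the C19 hydroxyl; CO supplies C18.

Step 12
Reactants: 17 18,19-lactone
Product: 18 7-hydroxy-8-ketone
Conditions: OsO4 (5 mol%), N-methylmorpholine N-oxide, acetone–H2O (10:1), 0 °C
Reagents that add atoms: osmium tetroxide, O=[Os](=O)(=O)=O; N-methylmorpholine N-oxide (terminal oxygen source), C[N+]1([O-])CCOCC1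
Why: Osmium-catalysed dihydroxylation (Upjohn conditions) of the electron-rich enol ether as a furan-sparing equivalent of the Rubottom oxidation; collapse of the silyl hemiketal gives the ketol. The conjugated lactone alkene and the furan react far more slowly, and the C7 configuration is irrelevant because step 13 oxidises it.

Step 13
Reactants: 18 7-hydroxy-8-ketone
Product: 19 diosphenol (8-hydroxy-8-en-7-one, C8=C9)
Conditions: Dess–Martin periodinane, NaHCO3, CH2Cl2, 0 °C to rt; then Et3N (1 equiv)
Reagents that add atoms: none
Why: Periodinane oxidation of the ketol gives the 1,2-dione, which enolises towards C9 to the more substituted conjugated diosphenol, as 3-alkylcyclohexane-1,2-diones do; this fixes the later double bond at C8=C9.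

Step 14
Reactants: 19 diosphenol
Product: 20 8-triflyloxy-8-en-7-one
Conditions: PhNTf2, Et3N, DMAP (cat.), CH2Cl2, 0 °C to rt
Reagents that add atoms: N-phenylbis(trifluoromethanesulfonimide), O=S(=O)(N(c1ccccc1)S(=O)(=O)C(F)(F)F)C(F)(F)F
Why: The acidic enol is O-triflated under mild base; the leaving group sits on C8 and the carbonyl on C7, so no ketone enolisation of uncertain direction is needed.

Step 15
Reactants: 20 8-triflyloxy-8-en-7-one
Product: 22 (7S)-hydroxy enol triflate with the free C12 methyl ketone, via (7S)-hydroxy triflate ketal 21 (not isolated)
Conditions: (R)-2-methyl-CBS-oxazaborolidine (0.5 equiv), catecholborane, toluene, −78 °C; then 1 M HCl, THF, rt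
Reagents that add atoms: water, O
Why: Corey–Bakshi–Shibata reduction with alkenyl C8 as the large and the C6 methylene as the small substituent; the (R)-catalyst delivers hydride to the face that gives the 7S alcohol (hydroxyl trans to C19) under reagent control. The acidic work-up removes the dioxolane before the acid-labile allylsilane is introduced.

Step 16
Reactants: 23 (chloromethyl)trimethylsilane; 22 (7S)-hydroxy enol triflate
Product: 26 allylsilane alcohol (CH2SiMe3 on C8, C8=C9, 7-OH), via (trimethylsilyl)methylmagnesium chloride 24 (not isolated), via (trimethylsilyl)methylzinc chloride 25 (not isolated)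
Conditions: 23, Mg, THF, 40 °C; ZnCl2, 0 °C; then 22, PdCl2(dppf) (5 mol%), THF, 50 °C
Reagents that add atoms: none
Why: Negishi coupling of the enol triflate with a silylmethylzinc reagent that has no β-hydrogen. Zinc is used because it tolerates the C12 ketone, the lactone and the free hydroxyl (extra equivalents); the hydroxyl is left unacylated so that no 2-(silylmethyl)allyl acetate, a trimethylenemethane precursor, meets zerovalent palladium.

Step 17
Reactants: 26 allylsilane alcohol
Product: 27 allylsilane 7-acetate
Conditions: Ac2O, pyridine, DMAP (cat.), CH2Cl2, 0 °C to rt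
Reagents that add atoms: acetic anhydride, CC(=O)OC(C)=O
Why: Standard acylation of the secondary allylic alcohol; the basic medium leaves the allylsilane untouched.

Step 18
Reactants: 27 allylsilane 7-acetate
Product: 28 C12 tert-butyldimethylsilyl enol ether (9,11-seco precursor)
Conditions: t-BuMe2SiOTf, Et3N, CH2Cl2, −78 to 0 °C
Reagents that add atoms: tert-butyldimethylsilyl trifluoromethanesulfonate, CC(C)(C)[Si](C)(C)OS(=O)(=O)C(F)(F)F
Why: Soft enolisation of the aryl methyl ketone, which is silylated far more readily than the acetate or the lactone; excess amine keeps the medium non-acidic for the allylsilane.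

Step 19
Reactants: 28 C12 tert-butyldimethylsilyl enol ether
Product: 29 target, (1R,5S,7S,9R,10S)
Conditions: reticulated vitreous carbon anode, Pt cathode, undivided cell, LiClO4 (0.1 M), MeOH–CH2Cl2 (1:4), 2,6-lutidine, constant current (8 mA), 2.2 F/mol, rt
Reagents that add atoms: none
Why: Proposed new method: one-electron anodic oxidation of the furan-conjugated silyl enol ether, the most easily oxidised π-system of 28, gives a radical cation whose terminus C11 is attacked by C9, the γ-carbon of the C8=C9 allylsilane; the β-silyl cation at C8 then loses Me3Si+ to methanol to give the C8=C17 methylene, and the C12 α-silyloxy radical is oxidised and loses its silyl group to give the ketone (two electrons overall, H2 at the cathode). The closest known reaction types are the anodic coupling of enol ether radical cations with allylsilanes, which builds quaternary carbons in five- and six-membered rings, and the anodic annulation of furans with silyl enol ethers; a seven-membered closure between a silyl enol ether and a tetrasubstituted allylsilane has not been shown. Ring C closes in a seven-membered mode that is exo with respect to C8=C9 and endo with respect to C11=C12, helped by the short, partly rigid tether (C10–C1–furan) between the two π-systems. The new centre C9 is controlled by that tether: C11 can reach C9 only on the face syn to the C10–C1 bond, which puts C20 cis to H10 (9R). The step needs oxidation of the enol ether–allylsilane pair ahead of the lactone, the acetate and the product 3-acylfuran, all of which have higher oxidation potentials, and it needs cyclisation to outrun methanol capture at C11, which the intramolecular setting and the low methanol content favour. 2,6-Lutidine keeps the medium non-acidic so that neither silyl group is lost by protonolysis before oxidation, and the charge is limited to avoid oxidising the furan of 29.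

## Compound list

1 | pent-1-en-3-one | CCC(=O)C=C | starting material
2 | (Z)-triisopropyl(penta-1,3-dien-3-yloxy)silane | C/C=C(\O[Si](C(C)C)(C(C)C)C(C)C)C=C | intermediate
3 | methyl 2,5-dihydroxybenzoate | COC(=O)c1cc(O)ccc1O | starting material
4 | methyl 3,6-dioxocyclohexa-1,4-diene-1-carboxylate | COC(=O)C1=CC(=O)C=CC1=O | intermediate
5 | Diels–Alder adduct (5S,9R,10S): cis-decalin with C1=O, C2=C3, C4=O, CO2Me on C5, C7=C8 with OSi(i-Pr)3 on C8, CH3 on C9; H10 cis to the ester, 9-CH3 cis to C1 | COC(=O)[C@@]12CC=C(O[Si](C(C)C)(C(C)C)C(C)C)[C@H](C)[C@@H]1C(=O)C=CC2=O | intermediate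
6 | 3-furoic acid | OC(=O)c1ccoc1 | starting material
7 | 1-(furan-3-yl)ethan-1-one | CC(=O)c1ccoc1 | intermediate
8 | 2-(furan-3-yl)-2-methyl-1,3-dioxolane | CC1(OCCO1)c1ccoc1 | intermediate
9 | [3-(2-methyl-1,3-dioxolan-2-yl)furan-2-yl]lithium | [Li]c1occc1C1(C)OCCO1 | intermediate (not isolated)
10 | dichloro[3-(2-methyl-1,3-dioxolan-2-yl)furan-2-yl]cerium | Cl[Ce](Cl)c1occc1C1(C)OCCO1 | intermediate (not isolated)
11 | dichlorocerium C1 alkoxide of the 1,2-adduct of 10 to 5 (furyl on the face of H10) | COC(=O)[C@@]12CC=C(O[Si](C(C)C)(C(C)C)C(C)C)[C@H](C)[C@@H]1[C@@](O[Ce](Cl)Cl)(c1occc1C1(C)OCCO1)C=CC2=O | intermediate (not isolated)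
12 | C1 tertiary acetate: 5 with C1 as C(OAc)[3-(2-methyl-1,3-dioxolan-2-yl)furan-2-yl]; C2=C3, C4=O | COC(=O)[C@@]12CC=C(O[Si](C(C)C)(C(C)C)C(C)C)[C@H](C)[C@@H]1[C@@](OC(C)=O)(c1occc1C1(C)OCCO1)C=CC2=O | intermediate
13 | β,γ-unsaturated ketone: C1=C2 with the furyl ketal on C1, C3H2, C4=O, CO2Me on C5 | COC(=O)[C@@]12CC=C(O[Si](C(C)C)(C(C)C)C(C)C)[C@H](C)[C@@H]1C(c1occc1C1(C)OCCO1)=CCC2=O | intermediate
14 | (1R)-1-furyl C4 ketone: H1, H10 and the C5 ester mutually cis | COC(=O)[C@@]12CC=C(O[Si](C(C)C)(C(C)C)C(C)C)[C@H](C)[C@@H]1[C@H](c1occc1C1(C)OCCO1)CCC2=O | intermediate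
15 | C4 enol triflate (C3=C4) of 14 | COC(=O)[C@@]12CC=C(O[Si](C(C)C)(C(C)C)C(C)C)[C@H](C)[C@@H]1[C@H](c1occc1C1(C)OCCO1)CC=C2OS(=O)(=O)C(F)(F)F | intermediate
16 | C19 primary alcohol (CH2OH on C5) of 15 | OC[C@@]12CC=C(O[Si](C(C)C)(C(C)C)C(C)C)[C@H](C)[C@@H]1[C@H](c1occc1C1(C)OCCO1)CC=C2OS(=O)(=O)C(F)(F)F | intermediate
17 | 18,19-lactone (C18=O on C4, C19H2–O on C5, C3=C4) with C7=C8 silyl enol ether | O=C1OC[C@@]23CC=C(O[Si](C(C)C)(C(C)C)C(C)C)[C@H](C)[C@@H]2[C@H](c2occc2C2(C)OCCO2)CC=C13 | intermediate
18 | 7-hydroxy-8-ketone (hydroxyl drawn on the face of C19) | O=C1OC[C@@]23C[C@@H](O)C(=O)[C@H](C)[C@@H]2[C@H](c2occc2C2(C)OCCO2)CC=C13 | intermediate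
19 | diosphenol: C7=O, C8(OH)=C9(CH3) | O=C1OC[C@@]23CC(=O)C(O)=C(C)[C@@H]2[C@H](c2occc2C2(C)OCCO2)CC=C13 | intermediate
20 | 8-triflyloxy-8-en-7-one | O=C1OC[C@@]23CC(=O)C(OS(=O)(=O)C(F)(F)F)=C(C)[C@@H]2[C@H](c2occc2C2(C)OCCO2)CC=C13 | intermediate
21 | (7S)-alcohol, C8 enol triflate, C12 still a dioxolane | O=C1OC[C@@]23C[C@H](O)C(OS(=O)(=O)C(F)(F)F)=C(C)[C@@H]2[C@H](c2occc2C2(C)OCCO2)CC=C13 | intermediate (not isolated)
22 | (7S)-alcohol, C8 enol triflate, 3-acetylfuran-2-yl on C1 | O=C1OC[C@@]23C[C@H](O)C(OS(=O)(=O)C(F)(F)F)=C(C)[C@@H]2[C@H](c2occc2C(C)=O)CC=C13 | intermediate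
23 | (chloromethyl)trimethylsilane | C[Si](C)(C)CCl | starting material
24 | (trimethylsilyl)methylmagnesium chloride | C[Si](C)(C)C[Mg]Cl | intermediate (not isolated)
25 | (trimethylsilyl)methylzinc chloride | C[Si](C)(C)C[Zn]Cl | intermediate (not isolated)
26 | allylsilane alcohol: CH2SiMe3 on C8, C8=C9, (7S)-OH | O=C1OC[C@@]23C[C@H](O)C(C[Si](C)(C)C)=C(C)[C@@H]2[C@H](c2occc2C(C)=O)CC=C13 | intermediate
27 | allylsilane (7S)-acetate with C12 methyl ketone | O=C1OC[C@@]23C[C@H](OC(C)=O)C(C[Si](C)(C)C)=C(C)[C@@H]2[C@H](c2occc2C(C)=O)CC=C13 | intermediate
28 | (1R,5S,7S,10S) 9,11-seco precursor: C9=C8 allylsilane, C12 tert-butyldimethylsilyl enol ether | C[Si](C)(C)CC=1[C@@H](OC(C)=O)C[C@@]23COC(=O)C2=CC[C@@H](c2occc2C(=C)O[Si](C)(C)C(C)(C)C)[C@H]3C=1C | intermediate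
29 | target, (1R,5S,7S,9R,10S) | C=C1[C@@H](OC(C)=O)C[C@@]23COC(=O)C2=CC[C@H]2c4occc4C(=O)C[C@]1(C)[C@H]23 | target

## Step count and least certain steps

Total: 19 steps. Longest linear sequence: 16 steps (steps 1, 3 and 6–19). Step 2 and steps 4–5 are side branches.

**Step 19 (key step, proposed new method).** The radical cation may be captured by methanol at C11 before it cyclises, the allylsilane may be protodesilylated, or the seven-membered closure may be too slow and give way to oligomerisation or furan oxidation. Fallback by known chemistry, with the polarity of the same bond reversed: from 22, Stille coupling with Bu3SnCH2OH (Pd(PPh3)4, LiCl, dioxane) gives the C17 allylic alcohol, the diol F1. Selective chlorination of the primary allylic hydroxyl (MsCl, LiCl, 2,4,6-collidine, DMF, 0 °C) gives the chloro alcohol F2, and acetylation (Ac2O, pyridine) gives the chloro acetate F3. LiN(SiMe3)2 (THF, −78 to 0 °C) then forms the C12 methyl-ketone enolate, whose C11 displaces chloride by intramolecular SN2′ attack at C9 (seven-membered ring preferred over the nine-membered SN2 mode), and the route is rejoined at 29.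

**Step 3.** The uncatalysed cycloaddition may compete and erode the enantioselectivity, or conjugate addition may stop without ring closure. Fallback by resolution: the thermal reaction of 4 with 2 (CH2Cl2, −40 °C) gives 5 as the racemate, which is taken through steps 6–10 unchanged (5 and 12–16 as racemates). Racemic 16 is esterified with (S)-2-methoxy-2-phenylacetic acid (DCC, DMAP) to the ester of the wanted enantiomer, the O-methylmandelate F4, and its diastereomer from the unwanted enantiomer, the O-methylmandelate F5. F4 is separated by chromatography and cleaved (K2CO3, MeOH, 0 °C), and the route is rejoined at 16.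

**Step 6.** Addition may occur at the C4 carbonyl, C10 may be deprotonated instead, or the furan may be lithiated at C5. Fallback through a condensation, which discriminates hindered ketones more sharply: from 5, hydrogenation of the ene-dione double bond (H2, Pd/C) gives the saturated 1,4-dione F6, and TsNHNH2 (MeOH, rt) condenses with the less hindered C1 ketone to give the tosylhydrazone F7. Separately, 8 is lithiated and quenched with BrCl2C–CCl2Br to give the 2-bromofuran ketal F8. Barluenga coupling of F7 with F8 (Pd2(dba)3, XPhos, LiOt-Bu, dioxane, 90 °C) forms the C1–C16 bond and the C1=C2 alkene together, and the route is rejoined at 13.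

**Step 8.** Facial selectivity may be poor, the double bond may migrate on the catalyst before reduction and so scramble C1, or the enol ether may be partly reduced. Fallback with a directing group: from 13, KN(SiMe3)2 and PhNTf2 give the dienyl triflate ester F9, and i-Bu2AlH frees the C19 hydroxyl to give the dienyl triflate alcohol F10. Hydroxyl-directed hydrogenation with [Ir(cod)(PCy3)(py)]PF6 (H2, CH2Cl2) then delivers hydrogen to C1=C2 from the C19 face, and the route is rejoined at 16.

**Step 15.** Reagent and substrate may be mismatched, or the CH2 next to quaternary C5 may not be read as the small group, giving low diastereoselectivity. Fallback by inversion: from 20, NaBH4 with CeCl3·7H2O (MeOH, −78 °C) gives the substrate-controlled alcohol; if this is the (7R)-alcohol F11, Mitsunobu reaction with 4-nitrobenzoic acid (PPh3, diisopropyl azodicarboxylate) gives the (7S)-4-nitrobenzoate F12. Methanolysis (K2CO3, MeOH) rejoins the route at 21, which is hydrolysed to 22 as in step 15.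

## Further compounds

F1 | step 19 | diol: 22 with CH2OH on C8 in place of the triflate | O=C1OC[C@@]23C[C@H](O)C(CO)=C(C)[C@@H]2[C@H](c2occc2C(C)=O)CC=C13
F2 | step 19 | chloro alcohol: CH2Cl on C8, (7S)-OH | O=C1OC[C@@]23C[C@H](O)C(CCl)=C(C)[C@@H]2[C@H](c2occc2C(C)=O)CC=C13
F3 | step 19 | chloro acetate: CH2Cl on C8, (7S)-OAc | O=C1OC[C@@]23C[C@H](OC(C)=O)C(CCl)=C(C)[C@@H]2[C@H](c2occc2C(C)=O)CC=C13
F4 | step 3 | (S)-O-methylmandelate of 16 | CO[C@@H](c1ccccc1)C(=O)OC[C@@]12CC=C(O[Si](C(C)C)(C(C)C)C(C)C)[C@H](C)[C@@H]1[C@H](c1occc1C1(C)OCCO1)CC=C2OS(=O)(=O)C(F)(F)F
F5 | step 3 | (S)-O-methylmandelate of the enantiomer of 16 | CO[C@@H](c1ccccc1)C(=O)OC[C@]12CC=C(O[Si](C(C)C)(C(C)C)C(C)C)[C@@H](C)[C@H]1[C@@H](c1occc1C1(C)OCCO1)CC=C2OS(=O)(=O)C(F)(F)F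
F6 | step 6 | saturated 1,4-dione (2,3-dihydro-5) | COC(=O)[C@@]12CC=C(O[Si](C(C)C)(C(C)C)C(C)C)[C@H](C)[C@@H]1C(=O)CCC2=O
F7 | step 6 | C1 tosylhydrazone of F6 | COC(=O)[C@@]12CC=C(O[Si](C(C)C)(C(C)C)C(C)C)[C@H](C)[C@@H]1C(=NNS(=O)(=O)c1ccc(C)cc1)CCC2=O
F8 | step 6 | 2-(2-bromofuran-3-yl)-2-methyl-1,3-dioxolane | Brc1occc1C1(C)OCCO1
F9 | step 8 | dienyl triflate ester: C1=C2 and C3=C4(OTf), CO2Me on C5 | COC(=O)[C@@]12CC=C(O[Si](C(C)C)(C(C)C)C(C)C)[C@H](C)[C@@H]1C(c1occc1C1(C)OCCO1)=CC=C2OS(=O)(=O)C(F)(F)F
F10 | step 8 | dienyl triflate alcohol: as F9 with CH2OH on C5 | OC[C@@]12CC=C(O[Si](C(C)C)(C(C)C)C(C)C)[C@H](C)[C@@H]1C(c1occc1C1(C)OCCO1)=CC=C2OS(=O)(=O)C(F)(F)F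
F11 | step 15 | (7R)-alcohol, C7 epimer of 21 | O=C1OC[C@@]23C[C@@H](O)C(OS(=O)(=O)C(F)(F)F)=C(C)[C@@H]2[C@H](c2occc2C2(C)OCCO2)CC=C13
F12 | step 15 | (7S)-4-nitrobenzoate of 21 | O=C1OC[C@@]23C[C@H](OC(=O)c4ccc(cc4)[N+](=O)[O-])C(OS(=O)(=O)C(F)(F)F)=C(C)[C@@H]2[C@H](c2occc2C2(C)OCCO2)CC=C13
A1 | alternative 1 | bridged eight-membered enol ether (O between C3 and C7, C7=C6, C4=C5) | C=C1C(=C)O[C@H]2C[C@H]3c4occc4C(=O)C[C@]1(C)[C@H]3C1=C2C(=O)OC1
A2 | alternative 1 | 7-oxo compound | C=C1C(=O)C[C@@]23COC(=O)C2=CC[C@H]2c4occc4C(=O)C[C@]1(C)[C@H]23
A3 | alternative 2 | 2-ethynyl cycloheptenone (C16=O, C13=C12, ethynyl on C13) | C=C1[C@@H](OC(C)=O)C[C@@]23COC(=O)C2=CC[C@H]2C(=O)C(C#C)=CC[C@]1(C)[C@H]23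
A4 | alternative 2 | 12-hydroxy furan (one C12 epimer drawn) | C=C1[C@@H](OC(C)=O)C[C@@]23COC(=O)C2=CC[C@H]2c4occc4[C@H](O)C[C@]1(C)[C@H]23
A5 | alternative 3 | 1,3-dien-18,19-olide with the furan-3-yl(silyloxy)ethyl chain on C9 | C=C1[C@@H](OC(C)=O)C[C@@]23COC(=O)C2=CC=C[C@H]3[C@@]1(C)C[C@H](O[Si](C)(C)C(C)(C)C)c1ccoc1
A6 | alternative 3 | ring C-closed 12-silyloxy compound | C=C1[C@@H](OC(C)=O)C[C@@]23COC(=O)C2=CC[C@H]2c4occc4[C@@H](O[Si](C)(C)C(C)(C)C)C[C@]1(C)[C@H]23
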